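**Retrosynthetic overview**
- Feature: in the cyclodecane ring the ketone carbon C1 and the methyl carbinol carbon C6 lie 1,6 across the ring. On the oxygenated arc C1–C2–C3–C4–C5–C6 the middle bond C3–C4 is the bond shared with the γ-butyrolactone, which is the retron of an oxy-Cope ring expansion.
- Endgame, read backwards: remove the C5 isobutyrate. Open the lactone to a 2-methylene-1,4-diol. Trace the C5/C6 diol to the 5E-alkene through its epoxide, and the C2 angelate to hydroxylation of an enolate.
- Key disconnection: a retro-[3,3] shift of the cyclodecenone enolate (cleave C3–C4, rejoin C1 to C6) gives a 1-dienyl-2-(alkoxyvinyl)-2,6-dimethylcyclohexanol.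
- The carbinol comes from a dienylcerium reagent (2-bromoallyl alcohol + bis-stannylethene) and an α-quaternary ketone. The ketone is made from meso-2,6-dimethylcyclohexanone by desymmetrising enolisation, orthoformate alkylation, Takai iodo-olefination and Cu-catalysed vinyl C–O coupling.
- Ring order: cyclohexane (bought), then the ten-membered carbocycle by 6→10 expansion (step 9), then the oxirane made (step 12) and opened (step 13), then the α-methylene-γ-butyrolactone (step 15).

Key step: step 9

Assumption: by analogy with 4-substituted cyclohexanones, the (R,R)-amide is taken to remove the axial proton at the (S)-α-carbon of 1; if the sense is opposite, the equally available (S,S)-amine is used and nothing else changes.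

Ring locants for all ten-membered compounds: C1 ketone, C2 acyloxy carbon, C3 carbon bearing the three-carbon side chain, C4 lactone-oxygen carbon, C5 isobutyrate carbon, C6 methyl carbinol carbon, C7–C9 methylenes, C10 CH(CH3).

**Step 1**
Reactants: 1 cis-2,6-dimethylcyclohexanone (meso)
Product: 3 (6R)-2,6-dimethyl-1-(trimethylsilyloxy)cyclohex-1-ene, via lithium enolate 2 (not isolated)
Conditions: (R,R)-bis(1-phenylethyl)amine, n-BuLi, THF, −78 °C; TMSCl present in situ, then 1, −100 → −78 °C
Reagents that add atoms: chlorotrimethylsilane, C[Si](C)(C)Cl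
Why: Enantiotopos-selective deprotonation of a meso ketone by a C2-symmetric chiral lithium amide removes the proton at one α-carbon only and leaves the (R)-CH(CH3) centre (later C10), while in-situ silylation traps the enolate before it can equilibrate.

**Step 2**
Reactants: 3 (6R)-silyl enol ether; 4 trimethyl orthoformate
Product: 5 (2S,6R)-2-(dimethoxymethyl)-2,6-dimethylcyclohexanone (methyls cis)
Conditions: TMSOTf (cat.), CH2Cl2, −78 °C
Reagents that add atoms: none
Why: In this Mukaiyama-type alkylation by the dimethoxycarbenium ion, allylic strain with the siloxy group pushes the C6 methyl pseudo-axial so that it shields its own face, and the electrophile should therefore enter trans to it and set the quaternary carbon as S.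

**Step 3**
Reactants: 5 keto acetal
Product: 6 (1S,3R)-1,3-dimethyl-2-oxocyclohexane-1-carbaldehyde (methyls cis)
Conditions: TFA, H2O, CH2Cl2, 0 °C
Reagents that add atoms: water, O
Why: This is an acid-catalysed acetal hydrolysis in which the formyl group sits on a quaternary carbon and cannot enolise, and the short cold exposure should leave the CH(CH3) centre unepimerised.

**Step 4**
Reactants: 6 keto aldehyde; 7 iodoform
Product: 8 (2S,6R)-2-[(E)-2-iodoethenyl]-2,6-dimethylcyclohexanone
Conditions: CrCl2, THF/dioxane, 0 °C → rt
Reagents that add atoms: none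
Why: In the Takai olefination the gem-dichromium reagent adds to aldehydes much faster than to a hindered ketone, and the bulky neopentyl-type substituent favours the E iodide.

**Step 5**
Reactants: 8 vinyl iodide; 9 4-methoxybenzyl alcohol
Product: 10 (2S,6R)-2-[(E)-2-(4-methoxybenzyloxy)ethenyl]-2,6-dimethylcyclohexanone
Conditions: CuI (cat.), 3,4,7,8-tetramethyl-1,10-phenanthroline (cat.), Cs2CO3, toluene, 80 °C
Reagents that add atoms: none
Why: Copper-catalysed Ullmann-type C–O coupling of a vinyl iodide with a primary alcohol proceeds with retention of alkene geometry, and any C6 epimer formed by the carbonate base is a separable diastereomer because the quaternary centre is fixed.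

**Step 6**
Reactants: 11 2-bromoprop-2-en-1-ol
Product: 12 (2-bromoallyloxy)(tert-butyl)dimethylsilane
Conditions: TBSCl, imidazole, CH2Cl2, 0 °C → rt
Reagents that add atoms: tert-butyldimethylsilyl chloride, CC(C)(C)[Si](C)(C)Cl
Why: Standard imidazole-promoted silylation masks the primary allylic alcohol against the organometallic and strongly basic steps that follow.

**Step 7**
Reactants: 12 bromoallyl silyl ether; 13 (E)-1,2-bis(tributylstannyl)ethene (used in excess)
Product: 14 tert-butyldimethyl{[(3E)-2-methylidene-4-(tributylstannyl)but-3-en-1-yl]oxy}silane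
Conditions: Pd(PPh3)4 (cat.), toluene, 90 °C
Reagents that add atoms: none
Why: In this Stille coupling only one stannyl group is transferred because the distannane is in excess, and both oxidative addition and transmetalation keep the alkene geometry, so the E-dienylstannane should result.

**Step 8**
Reactants: 10 ketone; 14 dienylstannane
Product: 17 (1S,2S,6R)-1-[(1E)-3-(tert-butyldimethylsilyloxymethyl)buta-1,3-dien-1-yl]-2-[(E)-2-(4-methoxybenzyloxy)ethenyl]-2,6-dimethylcyclohexan-1-ol (OH cis to both methyls; alkenyl groups cis), via dienyllithium 15 (not isolated), via dienylcerium dichloride 16 (not isolated)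
Conditions: 14, n-BuLi, THF, −78 °C; anhydrous CeCl3, −78 °C; 10, −78 → −30 °C; aq NaHCO3
Reagents that add atoms: none
Why: Tin–lithium exchange retains the E geometry, the weakly basic organocerium reagent adds 1,2 without enolising the hindered ketone, and attack along the equatorial trajectory of the diequatorial-methyl chair should place the hydroxyl axial, although this centre is not critical because step 9 erases it.

**Step 9**
Reactants: 17 dialkenylcyclohexanol
Product: 20 (2R,3R,4R,5E,10R)-3-[3-(tert-butyldimethylsilyloxy)prop-1-en-2-yl]-2-hydroxy-4-(4-methoxybenzyloxy)-6,10-dimethylcyclodec-5-en-1-one, via potassium alkoxide 18 (not isolated), via potassium enolate 19 (not isolated)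
Conditions: KH, 18-crown-6, THF, 0 °C → rt; then 2-(phenylsulfonyl)-3-phenyloxaziridine, −78 °C; aq NH4Cl
Reagents that add atoms: 2-(phenylsulfonyl)-3-phenyloxaziridine, O=S(=O)(c1ccccc1)N1OC1c1ccccc1
Why: KH converts 17 into alkoxide 18, whose charge weakens the bond between the carbinol carbon and the quaternary carbon, and a concerted [3,3] shift (anionic oxy-Cope rearrangement, in the ring-expanding form known for 1,2-divinylcyclohexanols) breaks that bond while the CH(OPMB) terminus of the enol ether bonds to the proximal CH terminus of the diene. The ten-membered ring is therefore closed by a four-carbon expansion of the six-membered ring rather than by end-to-end cyclisation, and the only new σ bond is C3–C4, the later lactone-fusion bond. The reacting conformer is the cyclohexane chair with both methyls and the dienyl group equatorial and the alkoxyvinyl group axial; in the chair-like six-centre array built on it the ring CH2 on the quaternary carbon is pseudo-equatorial, which gives the 5E alkene, and the OPMB group and the side-chain carbon, both on E alkenes, are pseudo-equatorial, so the vanishing quaternary centre is translated into (3R,4R) with anti hydrogens. Because no proton source is present, enolate 19 forms only towards C2, and the N-sulfonyloxaziridine (Davis-type enolate hydroxylation) should transfer oxygen to the enolate face turned away from the transannular alkene, giving (2R) with C10 as a spectator. The step needs chair over boat and a single pairing of alkene faces, which the diequatorial-methyl chair, the quaternary centre and the two E geometries secure, and a C1 epimer of 17 would feed the same ketone through its diequatorial-dialkenyl chair. The enol ether, diene, PMB ether and silyl ether are inert to KH, and the oxaziridine does not epoxidise alkenes at −78 °C.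

**Step 10**
Reactants: 20 hydroxy ketone; 21 angelic acid
Product: 23 (2R,3S,4R,5E,10R)-C2 angelate of 20 (PMB and TBS ethers retained), via mixed anhydride 22 (not isolated)
Conditions: 21, 2,4,6-trichlorobenzoyl chloride, Et3N, toluene, rt; then 20, 80 °C (no DMAP)
Reagents that add atoms: none
Why: Yamaguchi-type mixed-anhydride esterification run without a nucleophilic catalyst is the known way to transfer an angeloyl group without Z→E isomerisation, the C2 hydroxyl is the only free one, and its C–O bond is untouched so the configuration is kept.

**Step 11**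
Reactants: 23 angelate PMB ether
Product: 24 (2R,3S,4R,5E,10R)-C4 allylic alcohol (angelate at C2, TBS ether retained)
Conditions: DDQ, CH2Cl2/pH 7 buffer, 0 °C
Reagents that add atoms: none
Why: Oxidative cleavage of the 4-methoxybenzyl ether by DDQ goes through the stabilised benzylic oxocarbenium ion and spares the silyl ether, the esters and the unactivated alkenes under buffered conditions.

**Step 12**
Reactants: 24 allylic alcohol
Product: 25 (2R,3S,4S,5R,6R,10R)-5,6-epoxy-4-hydroxy compound (trans-epoxide, oxygen syn to the C4 hydroxyl)
Conditions: VO(acac)2 (cat.), t-BuOOH (decane), CH2Cl2, 0 °C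
Reagents that add atoms: tert-butyl hydroperoxide, CC(C)(C)OO
Why: In this vanadium-catalysed hydroxyl-directed epoxidation C4–H eclipses the alkene to avoid A(1,3) strain with the C6 methyl, which puts the hydroxyl on the peripheral face, so directed delivery and peripheral attack coincide to give the threo epoxy alcohol, while the merely homoallylic 1,1-disubstituted alkene and the electron-poor angelate react more slowly.

**Step 13**
Reactants: 25 epoxy alcohol
Product: 26 (2R,3S,4S,5R,6S,10R)-4,5,6-triol (angelate at C2, TBS ether retained)
Conditions: HClO4 (cat.), THF/H2O, 0 °C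
Reagents that add atoms: water, O
Why: In this acid-catalysed epoxide hydrolysis the protonated oxirane opens at tertiary C6, which carries positive charge best and is furthest from the withdrawing C4 hydroxyl, so oxygen arriving anti to the leaving oxygen inverts C6 to S and leaves C5 as R, the usual transannular hydride shifts being disfavoured because the cross-ring C–H bonds (C2, C10) flank the ketone, and any early silyl loss converges in step 14.

**Step 14**
Reactants: 26 silyl ether triol
Product: 27 (2R,3S,4S,5R,6S,10R)-tetraol with free 3-hydroxyprop-1-en-2-yl side chain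
Conditions: HF·pyridine, pyridine/THF, 0 °C → rt
Reagents that add atoms: none
Why: Fluoride-driven Si–O cleavage in a weakly acidic buffered medium frees the primary allylic alcohol and avoids the base-induced migration of the angelate to the neighbouring hydroxyls that basic fluoride could cause.

**Step 15**
Reactants: 27 tetraol
Product: 30 α-methylene-γ-butyrolactone diol (trans-fused at C3–C4; free C5 and C6 hydroxyls; angelate at C2), via hydroxy enal 28 (not isolated), via lactol 29 (not isolated)
Conditions: activated MnO2, CH2Cl2, rt
Reagents that add atoms: none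
Why: In this MnO2 oxidative lactonisation of a 2-methylene-1,4-diol only the primary allylic alcohol is activated, the enal is captured by the C4 hydroxyl as the kinetically favoured five-membered lactol and oxidised again, and C3 and C4 are untouched so the trans fusion set in step 9 is carried over.

**Step 16**
Reactants: 30 lactone diol
Product: 31 CNP0141258.2 (target)
Conditions: isobutyric anhydride, DMAP (cat.), pyridine, CH2Cl2, 0 °C
Reagents that add atoms: isobutyric anhydride, CC(C)C(=O)OC(=O)C(C)C
Why: DMAP-catalysed acylation esterifies the secondary C5 hydroxyl, whereas the tertiary C6 carbinol is too hindered to react under these mild conditions.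

**Compound list**
1 | cis-2,6-dimethylcyclohexanone (meso) | C[C@H]1CCC[C@@H](C)C1=O | starting material
2 | lithium (6R)-2,6-dimethylcyclohex-1-en-1-olate | C[C@@H]1CCCC(C)=C1[O-].[Li+] | intermediate
3 | (6R)-2,6-dimethyl-1-(trimethylsilyloxy)cyclohex-1-ene | C[C@@H]1CCCC(C)=C1O[Si](C)(C)C | intermediate
4 | trimethyl orthoformate | COC(OC)OC | starting material
5 | (2S,6R)-2-(dimethoxymethyl)-2,6-dimethylcyclohexanone | C[C@@H]1CCC[C@@](C)(C(OC)OC)C1=O | intermediate
6 | (1S,3R)-1,3-dimethyl-2-oxocyclohexane-1-carbaldehyde | C[C@@H]1CCC[C@@](C)(C=O)C1=O | intermediate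
7 | iodoform | IC(I)I | starting material
8 | (2S,6R)-2-[(E)-2-iodoethenyl]-2,6-dimethylcyclohexanone | C[C@@H]1CCC[C@@](C)(/C=C/I)C1=O | intermediate
9 | 4-methoxybenzyl alcohol | OCc1ccc(OC)cc1 | starting material
10 | (2S,6R)-2-[(E)-2-(4-methoxybenzyloxy)ethenyl]-2,6-dimethylcyclohexanone | C[C@@H]1CCC[C@@](C)(/C=C/OCc2ccc(OC)cc2)C1=O | intermediate
11 | 2-bromoprop-2-en-1-ol | OCC(Br)=C | starting material
12 | (2-bromoallyloxy)(tert-butyl)dimethylsilane | C=C(Br)CO[Si](C)(C)C(C)(C)C | intermediate
13 | (E)-1,2-bis(tributylstannyl)ethene | CCCC[Sn](CCCC)(CCCC)/C=C/[Sn](CCCC)(CCCC)CCCC | starting material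
14 | (E)-dienylstannane with silyl-protected hydroxymethyl | CCCC[Sn](CCCC)(CCCC)/C=C/C(=C)CO[Si](C)(C)C(C)(C)C | intermediate
15 | (E)-dienyllithium | [Li]/C=C/C(=C)CO[Si](C)(C)C(C)(C)C | intermediate
16 | (E)-dienylcerium dichloride | Cl[Ce](Cl)/C=C/C(=C)CO[Si](C)(C)C(C)(C)C | intermediate
17 | (1S,2S,6R)-cis-1,2-dialkenyl-2,6-dimethylcyclohexanol | C[C@@H]1CCC[C@@](C)(/C=C/OCc2ccc(OC)cc2)[C@@]1(O)/C=C/C(=C)CO[Si](C)(C)C(C)(C)C | intermediate
18 | potassium alkoxide of 17 | C[C@@H]1CCC[C@@](C)(/C=C/OCc2ccc(OC)cc2)[C@@]1([O-])/C=C/C(=C)CO[Si](C)(C)C(C)(C)C.[K+] | intermediate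
19 | potassium C1=C2 enolate of the (5E)-cyclodecenone (ring carbons cis across the enolate) | [K+].[O-]/C1=C/[C@@H](C(=C)CO[Si](C)(C)C(C)(C)C)[C@H](OCc2ccc(OC)cc2)/C=C(C)/CCC[C@H]1C | intermediate
20 | (2R,3R,4R,5E,10R)-2-hydroxy-4-PMBO-cyclodec-5-enone | O=C1[C@H](O)[C@@H](C(=C)CO[Si](C)(C)C(C)(C)C)[C@H](OCc2ccc(OC)cc2)/C=C(C)/CCC[C@H]1C | intermediate
21 | angelic acid, (Z)-2-methylbut-2-enoic acid | C/C=C(/C)C(=O)O | starting material
22 | angelic 2,4,6-trichlorobenzoic anhydride | C/C=C(/C)C(=O)OC(=O)c1c(Cl)cc(Cl)cc1Cl | intermediate
23 | (2R,3S,4R,5E,10R)-C2 angelate, C4 PMB ether | O=C1[C@H](OC(=O)/C(C)=C\C)[C@@H](C(=C)CO[Si](C)(C)C(C)(C)C)[C@H](OCc2ccc(OC)cc2)/C=C(C)/CCC[C@H]1C | intermediate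
24 | (2R,3S,4R,5E,10R)-C2 angelate, free C4 allylic alcohol | O=C1[C@H](OC(=O)/C(C)=C\C)[C@@H](C(=C)CO[Si](C)(C)C(C)(C)C)[C@H](O)/C=C(C)/CCC[C@H]1C | intermediate
25 | (2R,3S,4S,5R,6R,10R)-5,6-epoxy alcohol | O=C1[C@H](OC(=O)/C(C)=C\C)[C@@H](C(=C)CO[Si](C)(C)C(C)(C)C)[C@H](O)[C@H]2O[C@]2(C)CCC[C@H]1C | intermediate
26 | (2R,3S,4S,5R,6S,10R)-4,5,6-triol, TBS ether | O=C1[C@H](OC(=O)/C(C)=C\C)[C@@H](C(=C)CO[Si](C)(C)C(C)(C)C)[C@H](O)[C@@H](O)[C@@](C)(O)CCC[C@H]1C | intermediate
27 | (2R,3S,4S,5R,6S,10R)-tetraol | O=C1[C@H](OC(=O)/C(C)=C\C)[C@@H](C(=C)CO)[C@H](O)[C@@H](O)[C@@](C)(O)CCC[C@H]1C | intermediate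
28 | triol enal (side chain 3-oxoprop-1-en-2-yl) | O=C1[C@H](OC(=O)/C(C)=C\C)[C@@H](C(=C)C=O)[C@H](O)[C@@H](O)[C@@](C)(O)CCC[C@H]1C | intermediate
29 | five-membered lactol (anomers) | C=C1C(O)O[C@H]2[C@H]1[C@@H](OC(=O)/C(C)=C\C)C(=O)[C@H](C)CCC[C@](C)(O)[C@@H]2O | intermediate
30 | α-methylene lactone diol | C=C1C(=O)O[C@H]2[C@H]1[C@@H](OC(=O)/C(C)=C\C)C(=O)[C@H](C)CCC[C@](C)(O)[C@@H]2O | intermediate
31 | CNP0141258.2 | C=C1C(=O)O[C@H]2[C@H]1[C@@H](OC(=O)/C(C)=C\C)C(=O)[C@H](C)CCC[C@](C)(O)[C@@H]2OC(=O)C(C)C | target

Total step count: 16. Longest linear sequence: 14 (steps 1–5 and 8–16).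

**Steps most likely to fail**

**Step 9.**
- What may go wrong: the alkoxide may rearrange slowly or partly through a boat array. The enolate may drift to C10 by proton transfer. Most likely, the ring may relax before oxygen transfer, so that the oxaziridine meets the other enolate face.
- Fallback: C2 is set by substitution instead of by face selection.
- It sets out from 17. The same rearrangement and hydroxylation is accepted with the opposite outcome and gives the (2S)-hydroxy ketone F1.
- F1 is esterified with angelic acid 21 under Mitsunobu conditions (PPh3, DIAD, toluene, 0 °C). SN2 displacement next to the carbonyl inverts C2.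
- The route is rejoined at 23, and step 10 is not needed for this material.

**Step 13.**
- What may go wrong: water may capture an open tertiary cation from the front, with loss of inversion. The free C4 hydroxyl or the C1 carbonyl may interfere through hemiketal or ether formation. Elimination or a hydride shift to a ketone may occur, and the silyl ether may be lost early.
- Fallback: the oxirane is opened only after the lactone has been closed, on a more rigid substrate without the neighbouring free hydroxyl or the silyl ether.
- It sets out from 25. Buffered fluoride (TBAF/AcOH, THF) gives the epoxy diol F2.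
- MnO2 oxidative lactonisation then gives the epoxy α-methylene lactone F3.
- Aqueous acid hydrolysis of F3 at the tertiary carbon rejoins the route at 30.

**Step 1.**
- What may go wrong: the amide may discriminate poorly between the two enantiotopic protons, or enolate equilibration may erode the selectivity. The material would then not be a single enantiomer.
- Fallback: the quaternary carbon is made first by asymmetric catalysis, and the CH(CH3) centre is adjusted afterwards.
- It sets out from 1. Enolate O-acylation with allyl chloroformate gives the racemic allyl enol carbonate F4.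
- Palladium-catalysed decarboxylative asymmetric allylic alkylation (Pd2(dba)3, (S)-t-Bu-PHOX, chosen by analogy with 2-methylcyclohexanone substrates) gives (2S)-2-allyl-2,6-dimethylcyclohexanone as a C6 epimer mixture F5.
- Base equilibration, chromatographic separation and recycling of the unwanted epimer give the (2S,6R)-allyl ketone F6.
- Transition-metal-catalysed alkene isomerisation gives the (E)-propenyl ketone F7.
- Ozonolysis with reductive work-up rejoins the route at 6.

**Further compounds**
F1 | step 9 | (2S,3R,4R,5E,10R)-2-hydroxy epimer of 20 | O=C1[C@@H](O)[C@@H](C(=C)CO[Si](C)(C)C(C)(C)C)[C@H](OCc2ccc(OC)cc2)/C=C(C)/CCC[C@H]1C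
F2 | step 13 | epoxy diol (desilylated 25) | O=C1[C@H](OC(=O)/C(C)=C\C)[C@@H](C(=C)CO)[C@H](O)[C@H]2O[C@]2(C)CCC[C@H]1C
F3 | step 13 | 5,6-epoxy α-methylene-γ-butyrolactone | C=C1C(=O)O[C@H]2[C@H]1[C@@H](OC(=O)/C(C)=C\C)C(=O)[C@H](C)CCC[C@@]3(C)O[C@H]23
F4 | step 1 | allyl 2,6-dimethylcyclohex-1-en-1-yl carbonate (racemic) | C=CCOC(=O)OC1=C(C)CCCC1C
F5 | step 1 | (2S)-2-allyl-2,6-dimethylcyclohexanone, C6 epimer mixture | CC1CCC[C@@](C)(CC=C)C1=O
F6 | step 1 | (2S,6R)-2-allyl-2,6-dimethylcyclohexanone | C[C@@H]1CCC[C@@](C)(CC=C)C1=O
F7 | step 1 | (2S,6R)-2,6-dimethyl-2-[(E)-prop-1-en-1-yl]cyclohexanone | C[C@@H]1CCC[C@@](C)(/C=C/C)C1=O
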